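**Retrosynthetic overview**
1. Target 50 comes from BBr3 cleavage of the pentadeca-O-methyl ether 49; rings A, B, D and F enter as intact methoxylated arenes.
2. Feature: rings C and E are each a benzene with oxygen on C1, C3, C4 and C5, the two aryloxy groups para (C1, C4) and C–H at C2 and C6. C5–O maps onto a ketene carbonyl carbon, C4(OAr)/C3(OMe) onto the alkene of an aryloxy(methoxy)vinylketene, C2–H onto the former diazo carbon, and C1(OAr)/C6–H onto an aryl ethynyl ether.
3. Ring E (first): diazoketone 10 (carries ring F) + ynol ether 21 (carries ring D) → 26, forming E5–E6, E1–E2 and E4–E5. Ring C (second): DEF diazoketone 33 + AB ynol ether 44 → 49 by the same benzannulation.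
4. The aryloxyvinyl units come from vinylic substitution of phenols on chloroacrylate 4, the ethynyl ethers from the phenols and dichloroacetylene 17, which is made once from trichloroethylene (step 9); the only aryl–O–aryl bond made by coupling is A–O–B (Ullmann, step 19).
5. Order of ring formation: E (step 12), then C (step 23).

Key step: step 12

Assumption: the target has no stereocentre, so the only stereo-element carried is the Z geometry of the aryloxyvinyl double bonds (aryloxy trans to the carbonyl); the boron-bound aryloxides present in step 24 before aqueous work-up are an undefined mixture and are not numbered.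

Abbreviations used in names: ArF = 3,4,5-trimethoxyphenyl; ArD = 6-(benzyloxy)-2,3,4-trimethoxyphenyl; ArDEF = 2-[3,5-dimethoxy-4-(3,4,5-trimethoxyphenoxy)phenoxy]-3,4,5-trimethoxyphenyl; ArAB = 2,3,4-trimethoxy-6-(2,4,6-trimethoxyphenoxy)phenyl.

**Route**

Step 1
Reactants: 1 methyl methoxyacetate
Product: 2 sodium 2,3-dimethoxy-3-oxoprop-1-en-1-olate (sodium enolate of methyl 2-methoxy-3-oxopropanoate)
Conditions: NaH, HCO2Me (excess), THF, 0 °C → rt; salt collected by filtration
Reagents that add atoms: methyl formate, COC=O; sodium hydride, [Na+].[H-]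
Why: A crossed Claisen condensation of the ester enolate with the non-enolisable formate should be driven to completion by deprotonation of the 1,3-dicarbonyl product, which separates as its sodium salt.

Step 2
Reactants: 2 sodium 2,3-dimethoxy-3-oxoprop-1-en-1-olate
Product: 4 methyl (Z)-3-chloro-2-methoxyprop-2-enoate, via enol chlorooxalate 3 (not isolated)
Conditions: (COCl)2, DMF (cat.), CH2Cl2, 0 °C → rt; distillation
Reagents that add atoms: oxalyl chloride, O=C(Cl)C(Cl)=O
Why: O-Acylation of the enolate followed by addition–elimination of chloride at the β-carbon (the Vilsmeier-type chlorination that turns 1,3-dicarbonyl enols into β-chloro enones) should give the β-chloroacrylate with loss of CO and CO2, the isomer with chlorine trans to the ester being expected.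

Step 3
Reactants: 4 methyl (Z)-3-chloro-2-methoxyprop-2-enoate; 5 3,4,5-trimethoxyphenol
Product: 6 methyl (Z)-2-methoxy-3-(3,4,5-trimethoxyphenoxy)prop-2-enoate
Conditions: K2CO3, DMF, rt → 50 °C
Reagents that add atoms: none
Why: Nucleophilic vinylic substitution (addition–elimination) of a phenoxide on a β-chloroacrylate is a standard route to β-aryloxyacrylates with retention of geometry, and the Z isomer (aryloxy trans to the ester) is also the thermodynamically favoured one.

Step 4
Reactants: 6 methyl (Z)-2-methoxy-3-(3,4,5-trimethoxyphenoxy)prop-2-enoate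
Product: 8 (Z)-2-methoxy-3-(3,4,5-trimethoxyphenoxy)prop-2-enoic acid, via lithium carboxylate 7 (not isolated)
Conditions: LiOH·H2O, THF–H2O, 0 °C → rt; then 1 M HCl to pH 3, 0 °C
Reagents that add atoms: lithium hydroxide, [Li+].[OH-]
Why: Saponification of β-aryloxyacrylic esters is routine, and the carboxylate once formed deactivates the alkene toward conjugate displacement of the aryloxide.

Step 5
Reactants: 8 (Z)-2-methoxy-3-(3,4,5-trimethoxyphenoxy)prop-2-enoic acid
Product: 10 (Z)-1-diazo-3-methoxy-4-(3,4,5-trimethoxyphenoxy)but-3-en-2-one, via mixed anhydride 9 (not isolated)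
Conditions: i-BuOCOCl, Et3N, THF, −15 °C; then CH2N2 (Et2O), −15 → 0 °C
Reagents that add atoms: diazomethane, C=[N+]=[N-]
Why: Acylation of diazomethane by a mixed carbonic anhydride (the first stage of an Arndt–Eistert sequence) should give the diazoketone under acid-free conditions, and the trisubstituted alkene with donors on both carbons is a poor dipolarophile, so that pyrazoline formation should not compete.

Step 6
Reactants: 5 3,4,5-trimethoxyphenol
Product: 11 5-(benzyloxy)-1,2,3-trimethoxybenzene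
Conditions: BnBr, K2CO3, acetone, reflux
Reagents that add atoms: benzyl bromide, BrCc1ccccc1
Why: Williamson benzylation of an unhindered phenol installs the one group that is later removed without touching the methyl ethers.

Step 7
Reactants: 11 5-(benzyloxy)-1,2,3-trimethoxybenzene
Product: 13 6-(benzyloxy)-2,3,4-trimethoxybenzaldehyde, via iminium chloride 12 (not isolated)
Conditions: POCl3, DMF, 0 → 60 °C; then aq. NaOAc
Reagents that add atoms: N,N-dimethylformamide, CN(C)C=O; water, O
Why: Vilsmeier–Haack formylation should occur at the only type of free ring position, which is ortho to the benzyloxy group and ortho/para to two methoxy groups, so that no regioisomer can arise.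

Step 8
Reactants: 13 6-(benzyloxy)-2,3,4-trimethoxybenzaldehyde
Product: 15 6-(benzyloxy)-2,3,4-trimethoxyphenol, via aryl formate 14 (not isolated)
Conditions: mCPBA, CH2Cl2, 0 °C → rt; then K2CO3 (cat.), MeOH, rt, under Ar
Reagents that add atoms: 3-chloroperoxybenzoic acid, OOC(=O)c1cccc(Cl)c1
Why: Baeyer–Villiger (Dakin-type) oxidation of an electron-rich benzaldehyde proceeds by aryl migration to the formate, and mild methanolysis then frees the phenol only after the oxidant has been removed.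

Step 9
Reactants: 16 trichloroethylene
Product: 17 dichloroacetylene (dilute stock solution in THF)
Conditions: KH (1.1 equiv), MeOH (cat.), THF, 0 °C → rt, under N2; clear supernatant transferred by cannula, kept cold and never concentrated; the batch is divided between steps 10 and 21, which are run side by side
Reagents that add atoms: none
Why: Base-induced 1,2-dehydrochlorination of trichloroethylene, with potassium methoxide as the working base regenerated by KH, is the established laboratory preparation of dichloroacetylene as an ethereal solution that can be handled when kept dilute, cold and under inert gas.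

Step 10
Reactants: 15 6-(benzyloxy)-2,3,4-trimethoxyphenol; 17 dichloroacetylene
Product: 18 1-(benzyloxy)-2-{[(E)-1,2-dichloroethenyl]oxy}-3,4,5-trimethoxybenzene
Conditions: K2CO3 (0.5 equiv), DMF, 17 (THF solution, 1.5 equiv), 0 °C → rt, closed vessel under N2
Reagents that add atoms: none
Why: Nucleophilic anti addition of a phenoxide to the strongly electrophilic dichloroacetylene, with protonation of the chlorovinyl anion by further phenol so that the base acts only as a catalyst, is the elementary step behind the trichloroethylene route to (E)-1,2-dichlorovinyl aryl ethers and tolerates ortho substituents.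

Step 11
Reactants: 18 1-(benzyloxy)-2-{[(E)-1,2-dichloroethenyl]oxy}-3,4,5-trimethoxybenzene
Product: 21 1-(benzyloxy)-2-(ethynyloxy)-3,4,5-trimethoxybenzene (ring D ynol ether), via chloroethynyl ether 19 (not isolated), via lithium acetylide 20 (not isolated)
Conditions: n-BuLi (2.3 equiv), THF, −78 → −40 °C; then MeOH, −78 °C; used at once as a cold solution
Reagents that add atoms: none
Why: Vinylic deprotonation with loss of LiCl and then lithium–chlorine exchange is the known conversion of 1,2-dichlorovinyl ethers into lithium alkoxyacetylides, which on protonation should give the terminal ynol ether, here shielded by two ortho substituents.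

Step 12
Reactants: 10 (Z)-1-diazo-3-methoxy-4-(3,4,5-trimethoxyphenoxy)but-3-en-2-one; 21 1-(benzyloxy)-2-(ethynyloxy)-3,4,5-trimethoxybenzene
Product: 26 5-[6-(benzyloxy)-2,3,4-trimethoxyphenoxy]-3-methoxy-2-(3,4,5-trimethoxyphenoxy)phenol (DEF trimer with free ring E phenol), via vinylketene 22 (not isolated), via vinylcyclobutenone 23 (not isolated), via dienylketene 24 (not isolated), via cyclohexadienone 25 (not isolated)
Conditions: hν (medium-pressure Hg lamp, Pyrex, λ > 300 nm), 21 (1.3 equiv), degassed ClCH2CH2Cl, rt; then 80 °C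
Reagents that add atoms: none
Why: Irradiation expels N2 from 10 and Wolff rearrangement (1,2-shift of the alkenyl group) gives vinylketene 22, whose ketene C=C undergoes [2+2] cycloaddition with ynol ether 21 (bonds E5–E6 and E1–E2) to give 3-aryloxy-4-vinylcyclobutenone 23; on warming this opens by a 4π electrocyclic reaction to dienylketene 24, which closes by a 6π electrocyclic reaction (bond E4–E5) to dienone 25, and enolisation gives phenol 26. The closest known reaction type is the Danheiser benzannulation in its photochemical Wolff variant with alkoxyacetylenes as ketenophiles, which delivers resorcinol monoethers of this substitution pattern. Ring E is closed by a thermal six-electron disrotatory electrocyclisation of the (3E)-dienylketene with the ketene carbon as the sp terminus, and aromatisation makes the sequence irreversible. No stereocentre remains, because the sp3 carbons of 23 and 25 are erased on aromatisation. The one selectivity needed is the orientation of the ketene–alkyne cycloaddition: the polarisation of the ynol ether directs its unsubstituted nucleophilic carbon to the ketene carbonyl carbon and its oxygen-bearing carbon to the ketene α-carbon, which places the ring D aryloxy group meta to the new hydroxyl and para to the ring F aryloxy group. The Z geometry of the enol ether of 10 puts hydrogen, not the aryloxy group, on the inside of the closing triene.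

Step 13
Reactants: 26 5-[6-(benzyloxy)-2,3,4-trimethoxyphenoxy]-3-methoxy-2-(3,4,5-trimethoxyphenoxy)phenol
Product: 27 1-[6-(benzyloxy)-2,3,4-trimethoxyphenoxy]-3,5-dimethoxy-4-(3,4,5-trimethoxyphenoxy)benzene
Conditions: MeI, K2CO3, DMF, rt
Reagents that add atoms: iodomethane, CI
Why: Williamson methylation masks the ring E phenol so that the ring D oxygen is the only free phenol after debenzylation.

Step 14
Reactants: 27 1-[6-(benzyloxy)-2,3,4-trimethoxyphenoxy]-3,5-dimethoxy-4-(3,4,5-trimethoxyphenoxy)benzene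
Product: 28 2-[3,5-dimethoxy-4-(3,4,5-trimethoxyphenoxy)phenoxy]-3,4,5-trimethoxyphenol (DEF phenol)
Conditions: H2 (1 atm), 10% Pd/C, EtOAc–MeOH, rt
Reagents that add atoms: none
Why: Hydrogenolysis cleaves the benzyl ether selectively, since methyl and diaryl ethers are inert and the molecule holds no other reducible group.

Step 15
Reactants: 28 2-[3,5-dimethoxy-4-(3,4,5-trimethoxyphenoxy)phenoxy]-3,4,5-trimethoxyphenol; 4 methyl (Z)-3-chloro-2-methoxyprop-2-enoate
Product: 29 methyl (Z)-3-{2-[3,5-dimethoxy-4-(3,4,5-trimethoxyphenoxy)phenoxy]-3,4,5-trimethoxyphenoxy}-2-methoxyprop-2-enoate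
Conditions: K2CO3, DMF, 50 °C
Reagents that add atoms: none
Why: The vinylic substitution of step 3 is repeated on a phenoxide with one ortho substituent, the small β-chloroacrylate being a sterically undemanding electrophile.

Step 16
Reactants: 29 methyl (Z)-3-(ArDEF-oxy)-2-methoxyprop-2-enoate
Product: 31 (Z)-3-{2-[3,5-dimethoxy-4-(3,4,5-trimethoxyphenoxy)phenoxy]-3,4,5-trimethoxyphenoxy}-2-methoxyprop-2-enoic acid, via lithium carboxylate 30 (not isolated)
Conditions: LiOH·H2O, THF–H2O, 0 °C → rt; then 1 M HCl to pH 3, 0 °C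
Reagents that add atoms: lithium hydroxide, [Li+].[OH-]
Why: Ester saponification as in step 4, with aryl methyl and diaryl ethers stable to aqueous hydroxide.

Step 17
Reactants: 31 (Z)-3-(ArDEF-oxy)-2-methoxyprop-2-enoic acid
Product: 33 (Z)-1-diazo-4-{2-[3,5-dimethoxy-4-(3,4,5-trimethoxyphenoxy)phenoxy]-3,4,5-trimethoxyphenoxy}-3-methoxybut-3-en-2-one, via mixed anhydride 32 (not isolated)
Conditions: i-BuOCOCl, Et3N, THF, −15 °C; then CH2N2 (Et2O), −15 → 0 °C
Reagents that add atoms: diazomethane, C=[N+]=[N-]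
Why: Acylation of diazomethane through the mixed carbonic anhydride as in step 5, again on a donor-substituted trisubstituted alkene that should resist dipolar cycloaddition.

Step 18
Reactants: 34 5-bromo-1,2,3-trimethoxybenzene
Product: 36 6-bromo-2,3,4-trimethoxybenzaldehyde, via α-chloro ether 35 (not isolated)
Conditions: Cl2CHOMe, TiCl4, CH2Cl2, −10 → 0 °C; then H2O
Reagents that add atoms: dichloromethyl methyl ether, COC(Cl)Cl; water, O
Why: Rieche formylation should attack the only type of free position, ortho to bromine and ortho/para to methoxy groups, and hydrolysis of the α-chloro ether gives the aldehyde.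

Step 19
Reactants: 36 6-bromo-2,3,4-trimethoxybenzaldehyde; 37 2,4,6-trimethoxyphenol
Product: 38 2,3,4-trimethoxy-6-(2,4,6-trimethoxyphenoxy)benzaldehyde (AB aldehyde)
Conditions: CuI (10 mol %), picolinic acid (20 mol %), K3PO4, DMSO, 90 °C, under Ar
Reagents that add atoms: none
Why: The Ullmann diaryl ether coupling places the steric demand on the nucleophile (a 2,6-disubstituted phenol, tolerated by the CuI/picolinic acid system) and uses an aryl bromide activated by its ortho formyl group.

Step 20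
Reactants: 38 2,3,4-trimethoxy-6-(2,4,6-trimethoxyphenoxy)benzaldehyde
Product: 40 2,3,4-trimethoxy-6-(2,4,6-trimethoxyphenoxy)phenol (AB phenol), via aryl formate 39 (not isolated)
Conditions: mCPBA, NaHCO3, CH2Cl2, 0 °C → rt; then K2CO3 (cat.), MeOH, rt, under Ar
Reagents that add atoms: 3-chloroperoxybenzoic acid, OOC(=O)c1cccc(Cl)c1
Why: Baeyer–Villiger oxidation of the doubly ortho-oxygenated benzaldehyde should give the formate by aryl migration, and methanolysis frees the ring B phenol next to the A–O–B ether.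

Step 21
Reactants: 40 2,3,4-trimethoxy-6-(2,4,6-trimethoxyphenoxy)phenol; 17 dichloroacetylene
Product: 41 2-{[(E)-1,2-dichloroethenyl]oxy}-3,4,5-trimethoxy-1-(2,4,6-trimethoxyphenoxy)benzene
Conditions: K2CO3 (0.5 equiv), DMF, 17 (THF solution, 1.5 equiv), 0 °C → rt, closed vessel under N2
Reagents that add atoms: none
Why: The phenoxide of 40 should add anti to dichloroacetylene as in step 10, the base again acting only as a catalyst.

Step 22
Reactants: 41 2-{[(E)-1,2-dichloroethenyl]oxy}-3,4,5-trimethoxy-1-(2,4,6-trimethoxyphenoxy)benzene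
Product: 44 2-(ethynyloxy)-3,4,5-trimethoxy-1-(2,4,6-trimethoxyphenoxy)benzene (AB ynol ether), via chloroethynyl ether 42 (not isolated), via lithium acetylide 43 (not isolated)
Conditions: n-BuLi (2.3 equiv), THF, −78 → −40 °C; then MeOH, −78 °C; used at once as a cold solution
Reagents that add atoms: none
Why: The elimination and lithium–chlorine exchange sequence of step 11, run at a temperature at which ring lithiation between methoxy groups should not compete.

Step 23
Reactants: 33 (Z)-1-diazo-4-(ArDEF-oxy)-3-methoxybut-3-en-2-one; 44 2-(ethynyloxy)-3,4,5-trimethoxy-1-(2,4,6-trimethoxyphenoxy)benzene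
Product: 49 2-{2-[3,5-dimethoxy-4-(3,4,5-trimethoxyphenoxy)phenoxy]-3,4,5-trimethoxyphenoxy}-3-methoxy-5-[2,3,4-trimethoxy-6-(2,4,6-trimethoxyphenoxy)phenoxy]phenol (pentadeca-O-methyl hexamer), via vinylketene 45 (not isolated), via vinylcyclobutenone 46 (not isolated), via dienylketene 47 (not isolated), via cyclohexadienone 48 (not isolated)
Conditions: hν (medium-pressure Hg lamp, Pyrex, λ > 300 nm), 44 (1.5 equiv), degassed ClCH2CH2Cl, rt; then 80 °C
Reagents that add atoms: none
Why: The Danheiser benzannulation of step 12 is repeated to build ring C, the ynol ether polarisation again fixing the ring B aryloxy group meta to the new hydroxyl and para to the ring D aryloxy group, with the large aryl groups remote from the reacting ketene and alkyne carbons.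

Step 24
Reactants: 49 pentadeca-O-methyl hexamer
Product: 50 2-[2-(4-{2-[3,5-dihydroxy-4-(3,4,5-trihydroxyphenoxy)phenoxy]-3,4,5-trihydroxyphenoxy}-3,5-dihydroxyphenoxy)-3,4,5-trihydroxyphenoxy]benzene-1,3,5-triol (CNP0218077.0)
Conditions: BBr3 (excess), CH2Cl2, −78 °C → rt; then MeOH, H2O, 0 °C; Sephadex LH-20 under Ar
Reagents that add atoms: none
Why: Boron tribromide cleaves aryl methyl ethers at the O–CH3 bond and leaves diaryl ether bonds intact, so that exhaustive demethylation should free all sixteen hydroxyl groups.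

**Compound list**
1 | methyl methoxyacetate | COCC(=O)OC | starting material
2 | sodium 2,3-dimethoxy-3-oxoprop-1-en-1-olate (enolate geometry not defined) | [Na+].[O-]C=C(OC)C(=O)OC | intermediate
3 | methyl 3-[(chlorooxalyl)oxy]-2-methoxyprop-2-enoate (enol chlorooxalate) | COC(=O)C(OC)=COC(=O)C(Cl)=O | intermediate (not isolated)
4 | methyl (Z)-3-chloro-2-methoxyprop-2-enoate | COC(=O)/C(OC)=C/Cl | intermediate
5 | 3,4,5-trimethoxyphenol | COc1cc(O)cc(OC)c1OC | starting material
6 | methyl (Z)-2-methoxy-3-(3,4,5-trimethoxyphenoxy)prop-2-enoate | COC(=O)/C(OC)=C/Oc1cc(OC)c(OC)c(OC)c1 | intermediate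
7 | lithium (Z)-2-methoxy-3-(3,4,5-trimethoxyphenoxy)prop-2-enoate | [Li+].[O-]C(=O)/C(OC)=C/Oc1cc(OC)c(OC)c(OC)c1 | intermediate (not isolated)
8 | (Z)-2-methoxy-3-(3,4,5-trimethoxyphenoxy)prop-2-enoic acid | OC(=O)/C(OC)=C/Oc1cc(OC)c(OC)c(OC)c1 | intermediate
9 | isobutyl carbonic anhydride of acid 8 | CC(C)COC(=O)OC(=O)/C(OC)=C/Oc1cc(OC)c(OC)c(OC)c1 | intermediate (not isolated)
10 | (Z)-1-diazo-3-methoxy-4-(3,4,5-trimethoxyphenoxy)but-3-en-2-one | [N-]=[N+]=CC(=O)/C(OC)=C/Oc1cc(OC)c(OC)c(OC)c1 | intermediate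
11 | 5-(benzyloxy)-1,2,3-trimethoxybenzene | COc1cc(OCc2ccccc2)cc(OC)c1OC | intermediate
12 | N-{[6-(benzyloxy)-2,3,4-trimethoxyphenyl]methylidene}-N-methylmethanaminium chloride | C[N+](C)=Cc1c(OCc2ccccc2)cc(OC)c(OC)c1OC.[Cl-] | intermediate (not isolated)
13 | 6-(benzyloxy)-2,3,4-trimethoxybenzaldehyde | O=Cc1c(OCc2ccccc2)cc(OC)c(OC)c1OC | intermediate
14 | 6-(benzyloxy)-2,3,4-trimethoxyphenyl formate | O=COc1c(OCc2ccccc2)cc(OC)c(OC)c1OC | intermediate (not isolated)
15 | 6-(benzyloxy)-2,3,4-trimethoxyphenol | Oc1c(OCc2ccccc2)cc(OC)c(OC)c1OC | intermediate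
16 | trichloroethylene | ClC=C(Cl)Cl | starting material
17 | dichloroacetylene (handled only as a dilute THF solution) | ClC#CCl | intermediate
18 | 1-(benzyloxy)-2-{[(E)-1,2-dichloroethenyl]oxy}-3,4,5-trimethoxybenzene | Cl\C=C(Cl)/Oc1c(OCc2ccccc2)cc(OC)c(OC)c1OC | intermediate
19 | 1-(benzyloxy)-2-[(chloroethynyl)oxy]-3,4,5-trimethoxybenzene | ClC#COc1c(OCc2ccccc2)cc(OC)c(OC)c1OC | intermediate (not isolated)
20 | lithium {[2-(benzyloxy)-4,5,6-trimethoxyphenoxy]ethynide} | [Li]C#COc1c(OCc2ccccc2)cc(OC)c(OC)c1OC | intermediate (not isolated)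
21 | 1-(benzyloxy)-2-(ethynyloxy)-3,4,5-trimethoxybenzene | C#COc1c(OCc2ccccc2)cc(OC)c(OC)c1OC | intermediate
22 | (Z)-3-methoxy-4-(3,4,5-trimethoxyphenoxy)buta-1,3-dien-1-one (vinylketene) | O=C=C/C(OC)=C/Oc1cc(OC)c(OC)c(OC)c1 | intermediate (not isolated)
23 | 3-(ArD-oxy)-4-[(Z)-1-methoxy-2-(ArF-oxy)ethenyl]cyclobut-2-en-1-one (racemic) | O=C1C=C(Oc2c(OCc3ccccc3)cc(OC)c(OC)c2OC)C1/C(OC)=C/Oc1cc(OC)c(OC)c(OC)c1 | intermediate (not isolated)
24 | (3E,5Z)-3-(ArD-oxy)-5-methoxy-6-(ArF-oxy)hexa-1,3,5-trien-1-one (dienylketene) | O=C=C/C(Oc1c(OCc2ccccc2)cc(OC)c(OC)c1OC)=C\C(OC)=C\Oc1cc(OC)c(OC)c(OC)c1 | intermediate (not isolated)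
25 | 3-(ArD-oxy)-5-methoxy-6-(ArF-oxy)cyclohexa-2,4-dien-1-one (racemic) | O=C1C=C(Oc2c(OCc3ccccc3)cc(OC)c(OC)c2OC)C=C(OC)C1Oc1cc(OC)c(OC)c(OC)c1 | intermediate (not isolated)
26 | 5-[6-(benzyloxy)-2,3,4-trimethoxyphenoxy]-3-methoxy-2-(3,4,5-trimethoxyphenoxy)phenol | COc1cc(Oc2c(OC)cc(Oc3c(OCc4ccccc4)cc(OC)c(OC)c3OC)cc2O)cc(OC)c1OC | intermediate
27 | 1-[6-(benzyloxy)-2,3,4-trimethoxyphenoxy]-3,5-dimethoxy-4-(3,4,5-trimethoxyphenoxy)benzene | COc1cc(Oc2c(OC)cc(Oc3c(OCc4ccccc4)cc(OC)c(OC)c3OC)cc2OC)cc(OC)c1OC | intermediate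
28 | 2-[3,5-dimethoxy-4-(3,4,5-trimethoxyphenoxy)phenoxy]-3,4,5-trimethoxyphenol (ArDEF–OH) | COc1cc(Oc2c(OC)cc(Oc3c(O)cc(OC)c(OC)c3OC)cc2OC)cc(OC)c1OC | intermediate
29 | methyl (Z)-3-(ArDEF-oxy)-2-methoxyprop-2-enoate | COC(=O)/C(OC)=C/Oc1cc(OC)c(OC)c(OC)c1Oc1cc(OC)c(Oc2cc(OC)c(OC)c(OC)c2)c(OC)c1 | intermediate
30 | lithium (Z)-3-(ArDEF-oxy)-2-methoxyprop-2-enoate | [Li+].[O-]C(=O)/C(OC)=C/Oc1cc(OC)c(OC)c(OC)c1Oc1cc(OC)c(Oc2cc(OC)c(OC)c(OC)c2)c(OC)c1 | intermediate (not isolated)
31 | (Z)-3-(ArDEF-oxy)-2-methoxyprop-2-enoic acid | OC(=O)/C(OC)=C/Oc1cc(OC)c(OC)c(OC)c1Oc1cc(OC)c(Oc2cc(OC)c(OC)c(OC)c2)c(OC)c1 | intermediate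
32 | isobutyl carbonic anhydride of acid 31 | CC(C)COC(=O)OC(=O)/C(OC)=C/Oc1cc(OC)c(OC)c(OC)c1Oc1cc(OC)c(Oc2cc(OC)c(OC)c(OC)c2)c(OC)c1 | intermediate (not isolated)
33 | (Z)-1-diazo-4-(ArDEF-oxy)-3-methoxybut-3-en-2-one | [N-]=[N+]=CC(=O)/C(OC)=C/Oc1cc(OC)c(OC)c(OC)c1Oc1cc(OC)c(Oc2cc(OC)c(OC)c(OC)c2)c(OC)c1 | intermediate
34 | 5-bromo-1,2,3-trimethoxybenzene | COc1cc(Br)cc(OC)c1OC | starting material
35 | 1-bromo-2-[chloro(methoxy)methyl]-3,4,5-trimethoxybenzene | COC(Cl)c1c(Br)cc(OC)c(OC)c1OC | intermediate (not isolated)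
36 | 6-bromo-2,3,4-trimethoxybenzaldehyde | O=Cc1c(Br)cc(OC)c(OC)c1OC | intermediate
37 | 2,4,6-trimethoxyphenol | COc1cc(OC)c(O)c(OC)c1 | starting material
38 | 2,3,4-trimethoxy-6-(2,4,6-trimethoxyphenoxy)benzaldehyde | O=Cc1c(Oc2c(OC)cc(OC)cc2OC)cc(OC)c(OC)c1OC | intermediate
39 | 2,3,4-trimethoxy-6-(2,4,6-trimethoxyphenoxy)phenyl formate | O=COc1c(Oc2c(OC)cc(OC)cc2OC)cc(OC)c(OC)c1OC | intermediate (not isolated)
40 | 2,3,4-trimethoxy-6-(2,4,6-trimethoxyphenoxy)phenol (ArAB–OH) | Oc1c(Oc2c(OC)cc(OC)cc2OC)cc(OC)c(OC)c1OC | intermediate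
41 | 2-{[(E)-1,2-dichloroethenyl]oxy}-3,4,5-trimethoxy-1-(2,4,6-trimethoxyphenoxy)benzene | Cl\C=C(Cl)/Oc1c(Oc2c(OC)cc(OC)cc2OC)cc(OC)c(OC)c1OC | intermediate
42 | 2-[(chloroethynyl)oxy]-3,4,5-trimethoxy-1-(2,4,6-trimethoxyphenoxy)benzene | ClC#COc1c(Oc2c(OC)cc(OC)cc2OC)cc(OC)c(OC)c1OC | intermediate (not isolated)
43 | lithium [(ArAB-oxy)ethynide] | [Li]C#COc1c(Oc2c(OC)cc(OC)cc2OC)cc(OC)c(OC)c1OC | intermediate (not isolated)
44 | 2-(ethynyloxy)-3,4,5-trimethoxy-1-(2,4,6-trimethoxyphenoxy)benzene | C#COc1c(Oc2c(OC)cc(OC)cc2OC)cc(OC)c(OC)c1OC | intermediate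
45 | (Z)-4-(ArDEF-oxy)-3-methoxybuta-1,3-dien-1-one (vinylketene) | O=C=C/C(OC)=C/Oc1cc(OC)c(OC)c(OC)c1Oc1cc(OC)c(Oc2cc(OC)c(OC)c(OC)c2)c(OC)c1 | intermediate (not isolated)
46 | 3-(ArAB-oxy)-4-[(Z)-2-(ArDEF-oxy)-1-methoxyethenyl]cyclobut-2-en-1-one (racemic) | O=C1C=C(Oc2c(Oc3c(OC)cc(OC)cc3OC)cc(OC)c(OC)c2OC)C1/C(OC)=C/Oc1cc(OC)c(OC)c(OC)c1Oc1cc(OC)c(Oc2cc(OC)c(OC)c(OC)c2)c(OC)c1 | intermediate (not isolated)
47 | (3E,5Z)-3-(ArAB-oxy)-6-(ArDEF-oxy)-5-methoxyhexa-1,3,5-trien-1-one (dienylketene) | O=C=C/C(Oc1c(Oc2c(OC)cc(OC)cc2OC)cc(OC)c(OC)c1OC)=C\C(OC)=C\Oc1cc(OC)c(OC)c(OC)c1Oc1cc(OC)c(Oc2cc(OC)c(OC)c(OC)c2)c(OC)c1 | intermediate (not isolated)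
48 | 3-(ArAB-oxy)-6-(ArDEF-oxy)-5-methoxycyclohexa-2,4-dien-1-one (racemic) | O=C1C=C(Oc2c(Oc3c(OC)cc(OC)cc3OC)cc(OC)c(OC)c2OC)C=C(OC)C1Oc1cc(OC)c(OC)c(OC)c1Oc1cc(OC)c(Oc2cc(OC)c(OC)c(OC)c2)c(OC)c1 | intermediate (not isolated)
49 | 2-(ArDEF-oxy)-3-methoxy-5-(ArAB-oxy)phenol (pentadeca-O-methyl hexamer with free ring C phenol) | COc1cc(OC)c(Oc2cc(OC)c(OC)c(OC)c2Oc2cc(OC)c(Oc3cc(OC)c(OC)c(OC)c3Oc3cc(OC)c(Oc4cc(OC)c(OC)c(OC)c4)c(OC)c3)c(O)c2)c(OC)c1 | intermediate
50 | 2-[2-(4-{2-[3,5-dihydroxy-4-(3,4,5-trihydroxyphenoxy)phenoxy]-3,4,5-trihydroxyphenoxy}-3,5-dihydroxyphenoxy)-3,4,5-trihydroxyphenoxy]benzene-1,3,5-triol (CNP0218077.0) | Oc1cc(O)c(Oc2cc(O)c(O)c(O)c2Oc2cc(O)c(Oc3cc(O)c(O)c(O)c3Oc3cc(O)c(Oc4cc(O)c(O)c(O)c4)c(O)c3)c(O)c2)c(O)c1 | target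

**Step count**
Total: 24 steps. Longest linear sequence: 13 steps (steps 1–5, 12–17, 23, 24; the branch through steps 6–8, 10 and 11 is equally long).

**Steps most likely to fail**

Step 12. The polyoxygenated aryl ethers may absorb the light in competition with the diazoketone. The vinylketene may dimerise or be intercepted before it meets the ynol ether, and the terminal aryl ynol ether may polymerise during irradiation. The 3-aryloxycyclobutenone may also resist ring opening, and any E isomer of 10 would slow the 6π closure. Fallback (sets out from 15, comes back at 27, so steps 12 and 13 are bypassed): ring E is taken from a preformed arene and both of its ether bonds are made by copper chemistry in which the 2,6-disubstituted partner is always the phenol. Commercial 4-bromo-2,6-dimethoxyphenol and (3,4,5-trimethoxyphenyl)boronic acid are joined by Chan–Lam coupling (Cu(OAc)2, pyridine, 4 Å molecular sieves, CH2Cl2, air, rt) to give 5-bromo-1,3-dimethoxy-2-(3,4,5-trimethoxyphenoxy)benzene F1. Its unhindered C–Br bond is then coupled with phenol 15 under Ullmann conditions (CuI, picolinic acid, K3PO4, DMSO, 100 °C) to give 27.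

Step 23. The same processes as in step 12 apply, made worse by the larger chromophores, the low concentration of two precious partners and slower bimolecular capture of the ketene. Fallback (sets out from 28 and 40, comes back at 50): ring C is brought in as an arene. Phenol 28 is coupled with commercial 4-bromo-3,5-dimethoxybenzaldehyde, whose hindered C–Br bond is activated by the para formyl group (Ullmann: CuI, N,N-dimethylglycine, Cs2CO3, dioxane, 110 °C), to give 4-(ArDEF-oxy)-3,5-dimethoxybenzaldehyde F2. Baeyer–Villiger oxidation (mCPBA, CH2Cl2) gives 4-(ArDEF-oxy)-3,5-dimethoxyphenyl formate F3, and methanolysis (K2CO3, MeOH) gives 4-(ArDEF-oxy)-3,5-dimethoxyphenol F4. Tf2O and pyridine in CH2Cl2 convert it into 4-(ArDEF-oxy)-3,5-dimethoxyphenyl trifluoromethanesulfonate F5. Palladium-catalysed etherification of this unhindered triflate with the hindered phenol 40 (Pd(OAc)2, 2-di-tert-butylphosphino-2',4',6'-triisopropylbiphenyl, K3PO4, toluene, 100 °C) gives the hexadeca-O-methyl ether of the target F6. The BBr3 conditions of step 24 then give 50.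

Step 5 (the same operation recurs in step 17). Diazomethane may add as a 1,3-dipole across the conjugated double bond instead of being acylated, and the mixed anhydride may be attacked at the carbonate carbonyl and return the acid. Fallback (sets out from 6, comes back at 10): the diazo group is introduced by diazo transfer to a methyl ketone, with no diazomethane. Ester 6 is converted with MeNHOMe·HCl and i-PrMgCl (THF, −20 °C) into (Z)-N,2-dimethoxy-N-methyl-3-(3,4,5-trimethoxyphenoxy)prop-2-enamide F7. MeMgBr (THF, −20 → 0 °C) gives (Z)-3-methoxy-4-(3,4,5-trimethoxyphenoxy)but-3-en-2-one F8. Kinetic enolisation at the methyl group (LiN(SiMe3)2, THF, −78 °C) and trapping with CF3CO2CH2CF3 gives (Z)-1,1,1-trifluoro-5-methoxy-6-(3,4,5-trimethoxyphenoxy)hex-5-ene-2,4-dione F9. Detrifluoroacetylative diazo transfer (MsN3, Et3N, H2O, MeCN, rt) then gives 10.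

**Further compounds**
F1 | step 12 | 5-bromo-1,3-dimethoxy-2-(3,4,5-trimethoxyphenoxy)benzene | COc1cc(Oc2c(OC)cc(Br)cc2OC)cc(OC)c1OC
F2 | step 23 | 4-(ArDEF-oxy)-3,5-dimethoxybenzaldehyde | O=Cc1cc(OC)c(Oc2cc(OC)c(OC)c(OC)c2Oc2cc(OC)c(Oc3cc(OC)c(OC)c(OC)c3)c(OC)c2)c(OC)c1
F3 | step 23 | 4-(ArDEF-oxy)-3,5-dimethoxyphenyl formate | O=COc1cc(OC)c(Oc2cc(OC)c(OC)c(OC)c2Oc2cc(OC)c(Oc3cc(OC)c(OC)c(OC)c3)c(OC)c2)c(OC)c1
F4 | step 23 | 4-(ArDEF-oxy)-3,5-dimethoxyphenol | Oc1cc(OC)c(Oc2cc(OC)c(OC)c(OC)c2Oc2cc(OC)c(Oc3cc(OC)c(OC)c(OC)c3)c(OC)c2)c(OC)c1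
F5 | step 23 | 4-(ArDEF-oxy)-3,5-dimethoxyphenyl trifluoromethanesulfonate | FC(F)(F)S(=O)(=O)Oc1cc(OC)c(Oc2cc(OC)c(OC)c(OC)c2Oc2cc(OC)c(Oc3cc(OC)c(OC)c(OC)c3)c(OC)c2)c(OC)c1
F6 | step 23 | hexadeca-O-methyl ether of the target | COc1cc(OC)c(Oc2cc(OC)c(OC)c(OC)c2Oc2cc(OC)c(Oc3cc(OC)c(OC)c(OC)c3Oc3cc(OC)c(Oc4cc(OC)c(OC)c(OC)c4)c(OC)c3)c(OC)c2)c(OC)c1
F7 | step 5 | (Z)-N,2-dimethoxy-N-methyl-3-(3,4,5-trimethoxyphenoxy)prop-2-enamide | CON(C)C(=O)/C(OC)=C/Oc1cc(OC)c(OC)c(OC)c1
F8 | step 5 | (Z)-3-methoxy-4-(3,4,5-trimethoxyphenoxy)but-3-en-2-one | CC(=O)/C(OC)=C/Oc1cc(OC)c(OC)c(OC)c1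
F9 | step 5 | (Z)-1,1,1-trifluoro-5-methoxy-6-(3,4,5-trimethoxyphenoxy)hex-5-ene-2,4-dione | O=C(CC(=O)/C(OC)=C/Oc1cc(OC)c(OC)c(OC)c1)C(F)(F)F
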